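Ring A carries two neighbouring carbon substituents, the depside carbonyl on C1 and the side-chain CH2 on C6, with the C2 oxygen next to C1. That 1,2-relationship is cut back to an aryne: 3,5-dimethoxybenzyne, released from 3,5-dimethoxy-2-(trimethylsilyl)phenyl triflate, is slotted into a C–C bond of dimethyl malonate, so that C1–C(=O) and C6–CH2 form in one operation as a differentiated homophthalate diester. The free aliphatic ester is then grown into the heptyl ketone, the hindered ring ester becomes the acyl donor for the 4-OH of benzyl orsellinate (ring B), and the ketone stays masked as a dioxolane until the depside bond is in place.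

Key step: step 4

Remark: ring A is numbered with C1 bearing the ester carbonyl, C2 the hydroxyl, C4 the methoxy group and C6 the 2-oxononyl chain; ring B is the orsellinic acid ring, acylated at its C4 oxygen; the target has no stereocentre.

Step 1
Reactants: 1 3,5-dimethoxyphenol
Product: 2 2-bromo-3,5-dimethoxyphenol
Conditions: NBS (1.0 equiv), CH2Cl2, −78 °C to rt
Reagents that add atoms: N-bromosuccinimide, O=C1CCC(=O)N1Br
Why: Electrophilic aromatic bromination of the very electron-rich ring should go ortho to the free hydroxyl (C2 and C6 are equivalent, and hydrogen bonding of NBS to the phenol in cold CH2Cl2 disfavours C4 between the two methoxy groups), any C4 isomer being removed by chromatography.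

Step 2
Reactants: 2 2-bromo-3,5-dimethoxyphenol
Product: 3 (2-bromo-3,5-dimethoxyphenoxy)trimethylsilane
Conditions: HMDS, THF, 70 °C; evaporate
Reagents that add atoms: hexamethyldisilazane, C[Si](C)(C)N[Si](C)(C)C
Why: O-Silylation of a phenol with hexamethyldisilazane, driven by loss of ammonia, should give the aryl silyl ether cleanly enough to be used after evaporation.

Step 3
Reactants: 3 (2-bromo-3,5-dimethoxyphenoxy)trimethylsilane
Product: 5 3,5-dimethoxy-2-(trimethylsilyl)phenyl trifluoromethanesulfonate, via lithium 3,5-dimethoxy-2-(trimethylsilyl)phenolate 4 (not isolated)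
Conditions: n-BuLi, THF, −100 to −80 °C; then Tf2O, −100 °C to rt
Reagents that add atoms: trifluoromethanesulfonic anhydride, O=S(=O)(OS(=O)(=O)C(F)(F)F)C(F)(F)F
Why: Bromine–lithium exchange gives an aryllithium that undergoes a 1,3 O-to-C silyl shift (retro-Brook rearrangement) driven by formation of lithium phenolate 4, and O-sulfonylation of 4 by Tf2O should then give the ortho-silyl aryl triflate.

Step 4
Reactants: 5 3,5-dimethoxy-2-(trimethylsilyl)phenyl trifluoromethanesulfonate; 6 dimethyl malonate
Product: 8 methyl 2,4-dimethoxy-6-(2-methoxy-2-oxoethyl)benzoate (dimethyl 3,5-dimethoxyhomophthalate), via 3,5-dimethoxybenzyne 7 (not isolated)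
Conditions: CsF (3 equiv), 6 (3 equiv), MeCN, 70 °C
Reagents that add atoms: none
Why: Fluoride strips the trimethylsilyl group and triflate leaves, giving aryne 7; the malonate enolate adds to the aryne carbon remote from the flanking methoxy group, the aryl anion thus placed beside that oxygen attacks one ester carbonyl to give a four-membered ring alkoxide, and retro-aldol-type opening of that ring gives the homophthalate enolate, a net insertion of the aryne into a C–C sigma bond. The closest known reaction type is the fluoride-triggered acyl-alkylation of arynes from 2-silylaryl triflates with malonates and beta-ketoesters. No ring remains in the product, since the four-membered ring is only a transient that reopens at once, and no stereocentre is formed. The step needs regioselectivity, which the substrate should secure: the inductively withdrawing methoxy group next to the triple bond polarises the aryne so that carbon nucleophiles attack the distal carbon, placing CH2CO2Me on C6 and the carbonyl on C1 beside the C2 oxygen. It also needs mono-arylation, which the excess of 6 should secure because 6 is more acidic than product 8 and protonates its enolate.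

Step 5
Reactants: 8 methyl 2,4-dimethoxy-6-(2-methoxy-2-oxoethyl)benzoate
Product: 9 methyl 2-hydroxy-4-methoxy-6-(2-methoxy-2-oxoethyl)benzoate
Conditions: BCl3 (1.2 equiv), CH2Cl2, −78 to 0 °C; then H2O
Reagents that add atoms: none
Why: Chelation-controlled Lewis acid ether cleavage: BCl3 binds between the ring ester carbonyl and the C2 methoxy oxygen, so chloride should remove only that methyl group while the C4 ether and both esters stay intact.

Step 6
Reactants: 9 methyl 2-hydroxy-4-methoxy-6-(2-methoxy-2-oxoethyl)benzoate
Product: 10 2-[3-hydroxy-5-methoxy-2-(methoxycarbonyl)phenyl]acetic acid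
Conditions: LiOH·H2O (3 equiv), THF/H2O, 0 °C to rt; then 1 M HCl
Reagents that add atoms: lithium hydroxide, [Li+].[OH-]
Why: Saponification should touch only the unhindered aliphatic ester, because the ring ester is flanked on both sides and further deactivated by the ortho phenoxide formed under the conditions.

Step 7
Reactants: 10 2-[3-hydroxy-5-methoxy-2-(methoxycarbonyl)phenyl]acetic acid
Product: 11 methyl 2-hydroxy-4-methoxy-6-{2-[methoxy(methyl)amino]-2-oxoethyl}benzoate
Conditions: MeNHOMe·HCl, EDC·HCl, HOBt, N-methylmorpholine, CH2Cl2, 0 °C to rt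
Reagents that add atoms: N,O-dimethylhydroxylamine hydrochloride, CNOC.Cl
Why: Carbodiimide amide coupling through the HOBt active ester should convert the arylacetic acid into the Weinreb amide, the hydrogen-bonded C2 phenol being too poor a nucleophile to compete.

Step 8
Reactants: 11 methyl 2-hydroxy-4-methoxy-6-{2-[methoxy(methyl)amino]-2-oxoethyl}benzoate; 12 1-bromoheptane
Product: 14 methyl 2-hydroxy-4-methoxy-6-(2-oxononyl)benzoate, via heptylmagnesium bromide 13 (not isolated)
Conditions: 12, Mg turnings, THF, 40 °C; then 11 (0.3 equiv relative to 13), THF, −20 to 0 °C; then 1 M HCl, 0 °C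
Reagents that add atoms: none
Why: Weinreb ketone synthesis: after one equivalent of Grignard reagent 13 has deprotonated the phenol, addition to the N-methoxy-N-methylamide gives a magnesium-chelated tetrahedral intermediate that survives until the quench, so no tertiary alcohol should form and the hindered, phenoxide-deactivated ring ester is not attacked.

Step 9
Reactants: 14 methyl 2-hydroxy-4-methoxy-6-(2-oxononyl)benzoate
Product: 15 methyl 2-[(2-heptyl-1,3-dioxolan-2-yl)methyl]-6-hydroxy-4-methoxybenzoate
Conditions: HOCH2CH2OH, HC(OEt)3, TsOH·H2O (cat.), CH2Cl2, rt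
Reagents that add atoms: ethylene glycol, OCCO
Why: Acid-catalysed ketalisation with the orthoformate as water scavenger should run at room temperature, mild enough to avoid enol-lactonisation of the keto ester, and masks the ketone so that it cannot close onto the activated carboxyl later.

Step 10
Reactants: 15 methyl 2-[(2-heptyl-1,3-dioxolan-2-yl)methyl]-6-hydroxy-4-methoxybenzoate
Product: 16 2-[(2-heptyl-1,3-dioxolan-2-yl)methyl]-6-hydroxy-4-methoxybenzoic acid
Conditions: KOH, DMSO/H2O (4:1), 80 °C; then 1 M HCl to pH 3, 0 °C, extract at once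
Reagents that add atoms: potassium hydroxide, [K+].[OH-]
Why: Ester hydrolysis with poorly solvated hydroxide in aqueous DMSO, a standard way to open hindered ortho-hydroxy benzoates, should give the acid with the base-stable dioxolane untouched, while a cold and brief acidification and immediate use limit decarboxylation and ketal loss.

Step 11
Reactants: 17 orsellinic acid (2,4-dihydroxy-6-methylbenzoic acid)
Product: 18 benzyl 2,4-dihydroxy-6-methylbenzoate (benzyl orsellinate)
Conditions: BnBr, KHCO3, DMF, rt
Reagents that add atoms: benzyl bromide, BrCc1ccccc1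
Why: Bicarbonate deprotonates only the carboxylic acid, so SN2 alkylation with benzyl bromide should give the benzyl ester and leave both phenols free.

Step 12
Reactants: 16 2-[(2-heptyl-1,3-dioxolan-2-yl)methyl]-6-hydroxy-4-methoxybenzoic acid; 18 benzyl 2,4-dihydroxy-6-methylbenzoate
Product: 19 benzyl 4-({2-[(2-heptyl-1,3-dioxolan-2-yl)methyl]-6-hydroxy-4-methoxybenzoyl}oxy)-2-hydroxy-6-methylbenzoate
Conditions: DCC, DMAP (cat.), CH2Cl2, 0 °C to rt
Reagents that add atoms: none
Why: Steglich-type esterification: the C4 hydroxyl of 18 is the only unhindered, non-hydrogen-bonded phenol in either partner (each C2 hydroxyl is locked in a hydrogen bond to its ortho carbonyl), so carbodiimide activation of 16 should give the para-depside ester selectively, as in classical depside couplings.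

Step 13
Reactants: 19 benzyl 4-({2-[(2-heptyl-1,3-dioxolan-2-yl)methyl]-6-hydroxy-4-methoxybenzoyl}oxy)-2-hydroxy-6-methylbenzoate
Product: 20 benzyl 2-hydroxy-4-{[2-hydroxy-4-methoxy-6-(2-oxononyl)benzoyl]oxy}-6-methylbenzoate
Conditions: 2 M HCl, THF, rt
Reagents that add atoms: water, O
Why: Acid-catalysed ketal hydrolysis at room temperature should release the dialkyl ketone while the aryl ester and the benzyl ester, both stable to dilute aqueous acid, remain.

Step 14
Reactants: 20 benzyl 2-hydroxy-4-{[2-hydroxy-4-methoxy-6-(2-oxononyl)benzoyl]oxy}-6-methylbenzoate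
Product: 21 2-hydroxy-4-{[2-hydroxy-4-methoxy-6-(2-oxononyl)benzoyl]oxy}-6-methylbenzoic acid (CNP0320117.0)
Conditions: H2 (1 atm), 10% Pd/C, EtOAc, rt
Reagents that add atoms: none
Why: Catalytic hydrogenolysis of the benzyl ester under neutral conditions should free the carboxylic acid without touching the aliphatic ketone or the depside ester, so the acid- and base-sensitive target needs only filtration and evaporation.

Compound list
1 | 3,5-dimethoxyphenol | COc1cc(O)cc(OC)c1 | starting material
2 | 2-bromo-3,5-dimethoxyphenol | Oc1cc(OC)cc(OC)c1Br | intermediate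
3 | (2-bromo-3,5-dimethoxyphenoxy)trimethylsilane | C[Si](C)(C)Oc1cc(OC)cc(OC)c1Br | intermediate
4 | lithium 3,5-dimethoxy-2-(trimethylsilyl)phenolate | [Li+].[O-]c1cc(OC)cc(OC)c1[Si](C)(C)C | intermediate (not isolated)
5 | 3,5-dimethoxy-2-(trimethylsilyl)phenyl trifluoromethanesulfonate | COc1cc(OC)c([Si](C)(C)C)c(OS(=O)(=O)C(F)(F)F)c1 | intermediate
6 | dimethyl malonate | COC(=O)CC(=O)OC | starting material
7 | 3,5-dimethoxybenzyne (1,2-didehydro-3,5-dimethoxybenzene) | COC1=CC(OC)=CC#C1 | intermediate (not isolated)
8 | methyl 2,4-dimethoxy-6-(2-methoxy-2-oxoethyl)benzoate | COC(=O)Cc1cc(OC)cc(OC)c1C(=O)OC | intermediate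
9 | methyl 2-hydroxy-4-methoxy-6-(2-methoxy-2-oxoethyl)benzoate | COC(=O)Cc1cc(OC)cc(O)c1C(=O)OC | intermediate
10 | 2-[3-hydroxy-5-methoxy-2-(methoxycarbonyl)phenyl]acetic acid | OC(=O)Cc1cc(OC)cc(O)c1C(=O)OC | intermediate
11 | methyl 2-hydroxy-4-methoxy-6-{2-[methoxy(methyl)amino]-2-oxoethyl}benzoate | CON(C)C(=O)Cc1cc(OC)cc(O)c1C(=O)OC | intermediate
12 | 1-bromoheptane | CCCCCCCBr | starting material
13 | heptylmagnesium bromide | CCCCCCC[Mg]Br | intermediate (not isolated)
14 | methyl 2-hydroxy-4-methoxy-6-(2-oxononyl)benzoate | CCCCCCCC(=O)Cc1cc(OC)cc(O)c1C(=O)OC | intermediate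
15 | methyl 2-[(2-heptyl-1,3-dioxolan-2-yl)methyl]-6-hydroxy-4-methoxybenzoate | CCCCCCCC1(Cc2cc(OC)cc(O)c2C(=O)OC)OCCO1 | intermediate
16 | 2-[(2-heptyl-1,3-dioxolan-2-yl)methyl]-6-hydroxy-4-methoxybenzoic acid | CCCCCCCC1(Cc2cc(OC)cc(O)c2C(=O)O)OCCO1 | intermediate
17 | orsellinic acid (2,4-dihydroxy-6-methylbenzoic acid) | Cc1cc(O)cc(O)c1C(=O)O | starting material
18 | benzyl 2,4-dihydroxy-6-methylbenzoate | Cc1cc(O)cc(O)c1C(=O)OCc1ccccc1 | intermediate
19 | benzyl 4-({2-[(2-heptyl-1,3-dioxolan-2-yl)methyl]-6-hydroxy-4-methoxybenzoyl}oxy)-2-hydroxy-6-methylbenzoate | CCCCCCCC1(Cc2cc(OC)cc(O)c2C(=O)Oc2cc(C)c(C(=O)OCc3ccccc3)c(O)c2)OCCO1 | intermediate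
20 | benzyl 2-hydroxy-4-{[2-hydroxy-4-methoxy-6-(2-oxononyl)benzoyl]oxy}-6-methylbenzoate | CCCCCCCC(=O)Cc1cc(OC)cc(O)c1C(=O)Oc1cc(C)c(C(=O)OCc2ccccc2)c(O)c1 | intermediate
21 | 2-hydroxy-4-{[2-hydroxy-4-methoxy-6-(2-oxononyl)benzoyl]oxy}-6-methylbenzoic acid | CCCCCCCC(=O)Cc1cc(OC)cc(O)c1C(=O)Oc1cc(C)c(C(=O)O)c(O)c1 | target

Total step count: 14. Longest linear sequence: 13 steps (steps 1 to 10, then 12 to 14, from 3,5-dimethoxyphenol); step 11 is a one-step side branch.

Steps most likely to fail

Step 4. The aryne may be lost to protonation or self-reaction before it meets the enolate. The aryl anion may also be protonated before it closes onto the ester, which gives plain alpha-arylation instead of insertion, or the product enolate may be arylated a second time. Fallback by lateral metalation and carboxylation, setting out from 17 and coming back at 8: orsellinic acid 17 is exhaustively methylated (MeI, K2CO3, acetone, reflux) to methyl 2,4-dimethoxy-6-methylbenzoate F1. LDA (2.2 equiv, THF, −78 °C) then removes a proton from the ring methyl group, which is acidified by the ortho ester, and acylation of the benzylic anion with dimethyl carbonate gives 8.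

Step 12. Acylation of the phenol by the doubly ortho-substituted acid may be slower than rearrangement of the activated acid to the N-acylurea, self-acylation through the free C2 hydroxyl, or acid-promoted collapse of the ketal onto the carboxyl with enol-lactone formation. Fallback by capping the C2 hydroxyl so that the coupling can be forced, setting out from 15 and coming back at 21: 15 is O-benzylated (BnBr, K2CO3, DMF) to methyl 2-(benzyloxy)-6-[(2-heptyl-1,3-dioxolan-2-yl)methyl]-4-methoxybenzoate F2. Saponification (KOH, DMSO/H2O, 90 °C) gives 2-(benzyloxy)-6-[(2-heptyl-1,3-dioxolan-2-yl)methyl]-4-methoxybenzoic acid F3. With no free ortho hydroxyl, F3 can be driven onto 18 with excess DCC and stoichiometric DMAP in warm CH2Cl2 to give benzyl 4-({2-(benzyloxy)-6-[(2-heptyl-1,3-dioxolan-2-yl)methyl]-4-methoxybenzoyl}oxy)-2-hydroxy-6-methylbenzoate F4. 2 M HCl in THF unmasks the ketone to benzyl 4-{[2-(benzyloxy)-4-methoxy-6-(2-oxononyl)benzoyl]oxy}-2-hydroxy-6-methylbenzoate F5, and one hydrogenolysis (H2, 10% Pd/C, EtOAc) removes the benzyl ether and the benzyl ester together to give 21.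

Step 13. Under acid the ketal-derived oxocarbenium ion, or the enol of the freed ketone, may be captured by the neighbouring aryl ester carbonyl, so that lactonisation expels the ring B phenol and the depside bond is lost. Fallback with a ketal that is removed reductively, so that no acid meets the depside, setting out from 14 and coming back at 21: 14 is ketalised with racemic 1-phenylethane-1,2-diol (HC(OEt)3, TsOH·H2O cat., CH2Cl2) to methyl 2-[(2-heptyl-4-phenyl-1,3-dioxolan-2-yl)methyl]-6-hydroxy-4-methoxybenzoate F6, a diastereomer mixture of no consequence. Hydrolysis as in step 10 gives 2-[(2-heptyl-4-phenyl-1,3-dioxolan-2-yl)methyl]-6-hydroxy-4-methoxybenzoic acid F7, and coupling with 18 as in step 12 gives benzyl 4-({2-[(2-heptyl-4-phenyl-1,3-dioxolan-2-yl)methyl]-6-hydroxy-4-methoxybenzoyl}oxy)-2-hydroxy-6-methylbenzoate F8. Hydrogenolysis (H2, Pd(OH)2/C, EtOAc) then cleaves the benzyl ester and the benzylic C–O bond of the ketal like a benzyl ether; the hemiketal so formed falls apart to the ketone and 2-phenylethanol, giving 21 directly.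

Further compounds
F1 | step 4 | methyl 2,4-dimethoxy-6-methylbenzoate | COC(=O)c1c(C)cc(OC)cc1OC
F2 | step 12 | methyl 2-(benzyloxy)-6-[(2-heptyl-1,3-dioxolan-2-yl)methyl]-4-methoxybenzoate | CCCCCCCC1(Cc2cc(OC)cc(OCc3ccccc3)c2C(=O)OC)OCCO1
F3 | step 12 | 2-(benzyloxy)-6-[(2-heptyl-1,3-dioxolan-2-yl)methyl]-4-methoxybenzoic acid | CCCCCCCC1(Cc2cc(OC)cc(OCc3ccccc3)c2C(=O)O)OCCO1
F4 | step 12 | benzyl 4-({2-(benzyloxy)-6-[(2-heptyl-1,3-dioxolan-2-yl)methyl]-4-methoxybenzoyl}oxy)-2-hydroxy-6-methylbenzoate | CCCCCCCC1(Cc2cc(OC)cc(OCc3ccccc3)c2C(=O)Oc2cc(C)c(C(=O)OCc3ccccc3)c(O)c2)OCCO1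
F5 | step 12 | benzyl 4-{[2-(benzyloxy)-4-methoxy-6-(2-oxononyl)benzoyl]oxy}-2-hydroxy-6-methylbenzoate | CCCCCCCC(=O)Cc1cc(OC)cc(OCc2ccccc2)c1C(=O)Oc1cc(C)c(C(=O)OCc2ccccc2)c(O)c1
F6 | step 13 | methyl 2-[(2-heptyl-4-phenyl-1,3-dioxolan-2-yl)methyl]-6-hydroxy-4-methoxybenzoate | CCCCCCCC1(Cc2cc(OC)cc(O)c2C(=O)OC)OCC(c2ccccc2)O1
F7 | step 13 | 2-[(2-heptyl-4-phenyl-1,3-dioxolan-2-yl)methyl]-6-hydroxy-4-methoxybenzoic acid | CCCCCCCC1(Cc2cc(OC)cc(O)c2C(=O)O)OCC(c2ccccc2)O1
F8 | step 13 | benzyl 4-({2-[(2-heptyl-4-phenyl-1,3-dioxolan-2-yl)methyl]-6-hydroxy-4-methoxybenzoyl}oxy)-2-hydroxy-6-methylbenzoate | CCCCCCCC1(Cc2cc(OC)cc(O)c2C(=O)Oc2cc(C)c(C(=O)OCc3ccccc3)c(O)c2)OCC(c2ccccc2)O1
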